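**Analysis of the target**

Target 23 is an oxane (ring atoms O1, C2, C3, C4, C5, C6). It carries a 4‑hydroxyphenyl group at C2, an (E)‑4‑hydroxycinnamyl group at C3 and, at C5, an exocyclic carbinol carbon C7 bearing the third 4‑hydroxyphenyl ring. The stereocentres are C2 (R), C3 (S), C5 (R) and C7 (R), and the three ring substituents are all cis. In the chair with the C3 and C5 groups equatorial, the C2 aryl group is therefore axial, so the target is the less stable C2 epimer. Any step that lets the benzylic C2–O1 bond ionise, or that reduces a cyclic oxocarbenium ion, would drift to the 2,3‑trans isomer; C2 has to be fixed under kinetic, reagent control and kept away from acid afterwards. C2–O1 and C7–OH are both p‑oxygenated benzylic C–O bonds, the E‑styrene forbids hydrogenation and hydrogenolysis, and three phenols must be freed under mild conditions at the end. The difficulty lies in the all‑cis ring pattern, in the C5/C7 pair that lies partly outside the ring, and in avoiding late C–C bond formation next to these benzylic ethers. The route rests on one feature: C3 carries two three‑carbon, aryl‑terminated arms of the same origin. One is the intact cinnamyl group; the other, C4–C5–C7(Ar), is a cinnamyl unit whose alkene has taken up a CH2–O unit (C6) at C5 and an oxygen at C7, which is the formaldehyde Prins adduct of an E‑styrene. With C2 at the carboxyl oxidation level, C3 maps onto the central carbon of a symmetric dicinnamyl malonate.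

**Retrosynthetic reasoning**

Compound numbers are those of the steps and of the compound list below.

*Deprotection (23 from 22).* The three phenols and the C7 hydroxyl are carried as silyl ethers, so the last step is a single buffered fluoride treatment. No acid is used once the benzylic C2–O1 bond exists.

*O1–C6 (22 from 21).* The ring is opened at O1–C6 and not at O1–C2. Forming O1–C2 would mean substitution at an electron‑rich benzylic carbon, which ionises and gives the more stable 2,3‑trans oxane. Closing O1–C6 is an SN2 displacement at a primary carbon by the C2 alkoxide; C2 keeps the configuration it had as a carbinol and the axial aryl group is locked irreversibly.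

*C2 carbinol and C2–aryl bond (21 from 20; 20 from 17 and 19).* The carbinol in 21 is traced to aryl ketone 20, so that C2 is set by a reagent‑controlled hydride reduction in the open chain. The C2–aryl bond is cut next: 20 comes from N‑methoxy‑N‑methyl amide 17 and aryl Grignard reagent 19 (from bromide 18). The C6 oxygen is already a sulfonate in 17 (from hydroxy amide 16); it is thus protected against hemiketal formation and relactonisation and is activated for the closure without a protecting group of its own.

*Amide C–N bond (16 from 15).* Hydroxy amide 16 is the ring‑opened form of δ‑lactone 15. Lactone 15 has the same six ring atoms as the final oxane, and C3 is α to its carbonyl. The C3/C5 cis relationship can therefore be set in 15 by equilibration to the diequatorial isomer.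

*C3–H and lactone C2–O1 (15 from 13 through 14; 13 from 12; 12 from 11).* The hydrogen at C3 replaces a second carboxyl group, so 15 is traced to α‑methoxycarbonyl lactone 13. Its C7 silyl ether comes from hydroxy lactone 12. The silyl group is needed before any base treatment: a free C7 hydroxyl could translactonise onto C2 to an isomeric six‑membered lactone in which the stable C3 configuration is the wrong one. Lactone 12 is cut at C2–O1 to diol diester 11, in which the primary C6 hydroxyl attacks one ester of a malonate. C3 is now the malonate carbon, and which ester is attacked does not matter.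

*Acetal (11 from 9).* The 1,3‑diol of 11 is tied into the methylene acetal of dioxane 9. This must be opened without ionising the benzylic C7–O bond.

*C5–C6 and C7–O (9 from 7 and 8).* The dioxane is cut into one E‑styrene arm of dicinnamyl malonate 7 and two units of formaldehyde 8. This disconnection removes C6 and both oxygens and both new stereocentres at once and exposes the symmetry of 7. The forward reaction has to select one enantioface of the alkene, deliver the trans‑4,5‑dioxane and stop after one arm.

*C3–C4 and C3–CH2 (7 from 5 and two 4; 4 from 1).* Both arms are attached to dimethyl malonate 5 by a double palladium‑catalysed allylic alkylation with cinnamyl acetate 4, through monoalkylated 6. Acetate 4 comes from methyl 4‑hydroxycinnamate 1 by silylation (2), ester reduction (3) and acetylation.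

**Alternatives that were turned down**

Alternative 1: Both aryl carbinol–α‑carbon bonds, C2–C3 and C5–C7, are cut together. This leads to bis‑imide A1, a five‑carbon diacyl unit (C3–C4–C5 plus two acyl carbons) flanked by two benzyl‑oxazolidinone auxiliaries, and two molecules of aryl aldehyde A2. In the forward step both soft‑enolised magnesium enolates add anti to A2 and give the twofold‑symmetric bis‑aldol adduct A3; no ring is formed. In its favour, one known, auxiliary‑controlled operation sets all four stereocentres, and C2 and C3 are fixed directly. On this point it is stronger than the chosen route, which needs a reagent‑controlled ketone reduction and an equilibration. Against it, both acyl carbons are at the wrong oxidation level. After reduction there are two equivalent primary hydroxyls: one has to be activated alone for ring closure, and the other has to be extended by a two‑carbon styrenyl unit. That extension is an sp3–sp2 coupling at a β‑branched primary carbon, or a homologation and E‑selective olefination, carried out late and next to two electron‑rich benzylic C–O bonds. Adducts of electron‑rich aryl aldehydes are also prone to retro‑aldol cleavage, and two equivalents of auxiliary are consumed. The chosen route gives up some certainty at C2 and C3. In return it has the whole carbon skeleton, E‑cinnamyl group included, before the key step, uses a catalytic source of chirality, and needs no late C–C bond.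

Alternative 2: C3 and C5 are first tied together through a three‑carbon bridge, so that the oxane sits inside a 3‑oxabicyclo[3.3.1]nonene. O1–C6 and C5–C6 are then cut, which leads to the cyclohexenyl aryl carbinol A4 and formaldehyde 8. In the forward step acid converts A4 and 8 into a methylene oxocarbenium ion, the ring alkene attacks it, and proton loss gives bicycle A5 with the aryl group equatorial. Cleavage of the remaining alkene then gives a formyl group on C5 and a CH2–CHO arm on C3. In its favour, the bicycle forces C3 and C5 cis and places the aryl group equatorial on the bicycle, which is the axial, all‑cis arrangement of the monocyclic oxane. This is the most direct answer to the hardest stereochemical problem and is stronger than a reduction followed by kinetic closure. Against it, A4 already needs two stereocentres. The acid step acts on an electron‑rich benzylic carbinol, and the site of alkene attack and of proton loss must both be controlled. After ring cleavage the two aldehydes must be told apart, C7 has to be made by aryl addition to an α‑branched, epimerisable aldehyde without a strong control element, and the E‑styrene has to be made by a late olefination. The chosen route makes C5, C6 and C7 in one catalytic step on a substrate that already holds both aryl arms, and its endgame is shorter. Its control of C2 is weaker.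

Alternative 3: O1–C2 is cut and the C3 side chain is read as a malonyl group, so that C2, C3 and the malonate carbon form a donor–acceptor cyclopropane. The precursor is A6, a cis‑2‑aryl‑3‑alkyl cyclopropane‑1,1‑diester whose chain carries C5, C7 and the free C6 hydroxyl. In the forward step a Lewis acid activates the diester and the C6 hydroxyl opens the ring at the benzylic carbon with inversion, which gives the all‑cis oxane A7. In its favour, C2 follows stereospecifically from the cyclopropane geometry, the closure gives the all‑cis ring directly, and the electron‑poor sulfonate on the C2 aryl ring keeps the opening SN2‑like. At C2 this is stronger than the chosen route. Against it, A6 requires an enantio‑ and diastereoselective cis‑cyclopropanation of a Z‑alkene that already bears two stereocentres. Any SN1 leakage gives the 2,3‑trans isomer. The malonyl group of A7 must then lose one carbon and be turned into the E‑cinnamyl group (dealkoxycarbonylation, reduction to the aldehyde, olefination), and the aryl sulfonate needs a separate strongly basic deprotection. In the chosen route the malonate carbon is C3 itself, one carboxyl carbon becomes C2 and the other is lost as CO2, and no olefination is needed, so the step count is lower.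

Key step: step 5

**Remarks before the steps**

- Protecting groups: the phenols are carried as triisopropylsilyl ethers (TIPSO = triisopropylsilyloxy), not as tert‑butyldimethylsilyl ethers. Aryl triisopropylsilyl ethers should better withstand the iodide, amidine and alkoxide steps, and fluoride still removes them. The C7 hydroxyl is carried as its tert‑butyldimethylsilyl ether (TBSO).
- Catalyst of step 5: the starting point is the imidodiphosphorimidate acid built from two 3,3′‑bis[3,5‑bis(trifluoromethyl)phenyl]‑1,1′‑bi‑2‑naphthol units with two N‑trifluoromethanesulfonyl groups. The 3,3′‑aryl group is the variable to tune. The antipode that gives (4R,5R)‑9 is assumed to be identified on a model E‑β‑alkylstyrene.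
- Formaldehyde is numbered once (8) and is charged as paraformaldehyde.

**Steps**

Step 1
Reactants: 1 methyl (E)‑3‑(4‑hydroxyphenyl)prop‑2‑enoate (methyl 4‑hydroxycinnamate)
Product: 2 methyl (E)‑3‑[4‑(TIPSO)phenyl]prop‑2‑enoate
Conditions: i‑Pr3SiCl, imidazole, DMF, 0 °C → rt
Reagents that add atoms: triisopropylsilyl chloride, CC(C)[Si](Cl)(C(C)C)C(C)C
Why: Silylation of a phenol with a silyl chloride and imidazole is routine; the bulky silyl group is chosen for the stability of its aryl ethers in the later basic and nucleophilic steps.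

Step 2
Reactants: 2 methyl (E)‑3‑[4‑(TIPSO)phenyl]prop‑2‑enoate
Product: 3 (E)‑3‑[4‑(TIPSO)phenyl]prop‑2‑en‑1‑ol
Conditions: i‑Bu2AlH (2.2 equiv), CH2Cl2, −78 °C; aqueous potassium sodium tartrate
Reagents that add atoms: none
Why: 1,2‑Reduction of a cinnamate ester with i‑Bu2AlH at low temperature should give the allylic alcohol without touching the alkene or the aryl silyl ether.

Step 3
Reactants: 3 (E)‑3‑[4‑(TIPSO)phenyl]prop‑2‑en‑1‑ol
Product: 4 (E)‑3‑[4‑(TIPSO)phenyl]prop‑2‑en‑1‑yl acetate
Conditions: Ac2O, pyridine, 4‑(dimethylamino)pyridine (cat.), CH2Cl2, 0 °C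
Reagents that add atoms: acetic anhydride, CC(=O)OC(C)=O
Why: Plain acylation; the acetate is preferred to a halide because electron‑rich cinnamyl halides ionise and decompose, whereas the acetate is stable until palladium activates it.

Step 4
Reactants: 5 dimethyl malonate; 4 (E)‑3‑[4‑(TIPSO)phenyl]prop‑2‑en‑1‑yl acetate (2.3 equiv)
Product: 7 dimethyl 2,2‑bis{(E)‑3‑[4‑(TIPSO)phenyl]prop‑2‑en‑1‑yl}propanedioate, via monoallylated malonate 6 (not isolated)
Conditions: NaH (2.3 equiv), Pd(PPh3)4 (3 mol %), THF, 0 → 50 °C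
Reagents that add atoms: none
Why: Tsuji–Trost allylic alkylation: zerovalent palladium ionises the acetate to a syn‑η3‑cinnamyl complex that the malonate anion attacks at the unsubstituted terminus, giving the linear E product; the tertiary anion of 6 reacts in the same sense and even more selectively for the linear isomer.

Step 5
Reactants: 7 dimethyl 2,2‑bis{(E)‑3‑[4‑(TIPSO)phenyl]prop‑2‑en‑1‑yl}propanedioate; 8 formaldehyde (as paraformaldehyde, two units per dioxane)
Product: 9 dimethyl 2‑{(E)‑3‑[4‑(TIPSO)phenyl]prop‑2‑en‑1‑yl}‑2‑{[(4R,5R)‑4‑[4‑(TIPSO)phenyl]‑1,3‑dioxan‑5‑yl]methyl}propanedioate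
Conditions: (CH2O)n (1.2 equiv of CH2O per 7), chiral imidodiphosphorimidate acid [two 3,3′‑bis(3,5‑bis(trifluoromethyl)phenyl)‑BINOL units, N‑SO2CF3 groups] (5 mol %), cyclohexane/CHCl3, 0 °C → rt; recovered 7 recycled
Reagents that add atoms: none
Why: Proposed new method: the closest known reaction type is the catalytic enantioselective Prins reaction of aryl alkenes with paraformaldehyde under confined chiral Brønsted acids, and the acid‑catalysed racemic Prins reaction of E‑β‑alkyl‑p‑alkoxystyrenes to trans‑4‑aryl‑5‑alkyl‑1,3‑dioxanes is classical; new here are the enantioselective version on an internal E‑β‑alkylstyrene and its use on one of two identical arms. The acid activates formaldehyde, as its hemiformal dimer, inside the chiral pocket, and the alkene attacks through C5, the carbon remote from the aryl group, so that C5–C6 forms and positive charge builds up at benzylic C7, where the p‑silyloxy group stabilises it (Markovnikov regiocontrol). The hemiformal oxygen then bonds to C7 on the same face of the former alkene, in the same asynchronous event or directly after it, so the 1,3‑dioxane closes by six‑membered C7–O bond formation through a chair with the aryl group and the C4 chain equatorial. C5 is set by the alkene enantioface that the confined counter‑anion leaves open to formaldehyde (catalyst control). C7 follows from the E geometry and suprafacial addition, and the trans‑diequatorial dioxane is also the thermodynamic product should the benzylic C–O bond reopen. The two arms of 7 are homotopic and C3 bears two identical esters, so either arm gives the same compound and no stereocentre arises at C3. Selectivity for one arm is statistical and is enforced by keeping formaldehyde limiting and recycling 7; the bis‑dioxane is removed by chromatography.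

Step 6
Reactants: 9 dioxane malonate from step 5
Product: 11 dimethyl 2‑{(2R,3R)‑3‑hydroxy‑2‑(hydroxymethyl)‑3‑[4‑(TIPSO)phenyl]propyl}‑2‑{(E)‑3‑[4‑(TIPSO)phenyl]prop‑2‑en‑1‑yl}propanedioate, via silyl ether bipyridinium triflate 10 (not isolated)
Conditions: Me3SiOTf (3 equiv), 2,2′‑bipyridyl (4.5 equiv), CH2Cl2, 0 °C → rt; then H2O; aqueous NaHCO3
Reagents that add atoms: none
Why: Silyl triflate/2,2′‑bipyridyl cleavage of a methylene acetal: the weakly Lewis‑acidic N‑silylpyridinium opens the acetal at the acetal carbon, the oxocarbenium ion is trapped as an N‑(alkoxymethyl)pyridinium salt, and water releases the diol. No protic acid is present, so the benzylic C7–O bond, the aryl silyl ethers and the remaining styrene should not be ionised or cleaved, and C5 and C7 are untouched.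

Step 7
Reactants: 11 diol diester from step 6
Product: 12 methyl (5R)‑5‑{(R)‑hydroxy[4‑(TIPSO)phenyl]methyl}‑2‑oxo‑3‑{(E)‑3‑[4‑(TIPSO)phenyl]prop‑2‑en‑1‑yl}oxane‑3‑carboxylate (both C3 epimers)
Conditions: 1,8‑diazabicyclo[5.4.0]undec‑7‑ene (DBU, 0.2 equiv), toluene, 4 Å molecular sieves, rt; used crude
Reagents that add atoms: none
Why: Six‑membered lactonisation by intramolecular transesterification, helped by the quaternary C3 (Thorpe–Ingold effect); the primary C6 hydroxyl should react far faster than the hindered benzylic C7 hydroxyl. Either ester may be attacked, so C3 becomes a stereocentre of no consequence that is erased in step 9.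

Step 8
Reactants: 12 hydroxy lactone ester from step 7
Product: 13 methyl (5R)‑5‑{(R)‑(TBSO)[4‑(TIPSO)phenyl]methyl}‑2‑oxo‑3‑{(E)‑3‑[4‑(TIPSO)phenyl]prop‑2‑en‑1‑yl}oxane‑3‑carboxylate (both C3 epimers)
Conditions: t‑BuMe2SiOTf, 2,6‑lutidine, CH2Cl2, −78 → 0 °C
Reagents that add atoms: tert‑butyldimethylsilyl trifluoromethanesulfonate, CC(C)(C)[Si](C)(C)OS(=O)(=O)C(F)(F)F
Why: Silylation of a hindered secondary alcohol with a silyl triflate and a hindered base is standard; it removes the only nucleophile that could translactonise or form a second lactone in the basic steps that follow.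

Step 9
Reactants: 13 silylated lactone ester from step 8
Product: 15 (3S,5R)‑5‑{(R)‑(TBSO)[4‑(TIPSO)phenyl]methyl}‑3‑{(E)‑3‑[4‑(TIPSO)phenyl]prop‑2‑en‑1‑yl}oxan‑2‑one (3,5‑cis), via lactone epimer mixture 14 (not isolated)
Conditions: LiI (4 equiv), pyridine, H2O (2 equiv), 110 °C; work‑up; then DBU (1 equiv), toluene, 80 °C
Reagents that add atoms: none
Why: Krapcho‑type dealkoxycarbonylation: iodide removes the ester methyl group by SN2, the β‑carbonyl carboxylate loses CO2 and the lactone enolate is protonated. Base‑mediated epimerisation of the α‑centre then funnels both C3 epimers into the 3,5‑cis lactone, in which both substituents are equatorial, so C3 is set relative to C5 by thermodynamic control; any trans isomer left is separated and resubjected to the base.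

Step 10
Reactants: 15 cis lactone from step 9
Product: 16 (2S,4R,5R)‑5‑(TBSO)‑4‑(hydroxymethyl)‑N‑methoxy‑N‑methyl‑5‑[4‑(TIPSO)phenyl]‑2‑{(E)‑3‑[4‑(TIPSO)phenyl]prop‑2‑en‑1‑yl}pentanamide
Conditions: MeNH(OMe)·HCl (3 equiv), AlMe3 (3 equiv), CH2Cl2, 0 °C → rt; aqueous potassium sodium tartrate; used at once
Reagents that add atoms: N,O‑dimethylhydroxylamine hydrochloride, CNOC.Cl
Why: Aluminium‑amide aminolysis of a lactone to the Weinreb amide; the reagent is barely basic, so C3 should not epimerise, and the silyl ethers and the styrene are inert to it.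

Step 11
Reactants: 16 hydroxy Weinreb amide from step 10
Product: 17 (2S,4R,5R)‑5‑(TBSO)‑N‑methoxy‑N‑methyl‑4‑[(4‑methylphenylsulfonyloxy)methyl]‑5‑[4‑(TIPSO)phenyl]‑2‑{(E)‑3‑[4‑(TIPSO)phenyl]prop‑2‑en‑1‑yl}pentanamide
Conditions: p‑MeC6H4SO2Cl, Et3N, 4‑(dimethylamino)pyridine (cat.), CH2Cl2, 0 °C
Reagents that add atoms: p‑toluenesulfonyl chloride, Cc1ccc(cc1)S(Cl)(=O)=O
Why: Sulfonylation of the only free hydroxyl, a primary one; the tosylate stops relactonisation and later hemiketal formation and is the leaving group for step 14.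

Step 12
Reactants: 17 tosyloxy Weinreb amide from step 11; 18 (4‑bromophenoxy)triisopropylsilane
Product: 20 (2S,4R,5R)‑5‑(TBSO)‑1,5‑bis[4‑(TIPSO)phenyl]‑2‑{(E)‑3‑[4‑(TIPSO)phenyl]prop‑2‑en‑1‑yl}‑4‑[(4‑methylphenylsulfonyloxy)methyl]pentan‑1‑one, via arylmagnesium bromide 19 (not isolated)
Conditions: 18, Mg, THF, rt (gives 19, 2 equiv); then 17, THF, −20 → 0 °C; aqueous NH4Cl
Reagents that add atoms: none
Why: Weinreb ketone synthesis: the chelated tetrahedral adduct prevents over‑addition and releases the ketone only on quench, which also shields C3 from epimerisation. An uncatalysed aryl Grignard reagent should not displace a primary tosylate at or below 0 °C, and tosylate–bromide exchange, should it occur, leaves an equally good leaving group.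

Step 13
Reactants: 20 aryl ketone from step 12
Product: 21 (1R,2S,4R,5R)‑5‑(TBSO)‑1,5‑bis[4‑(TIPSO)phenyl]‑2‑{(E)‑3‑[4‑(TIPSO)phenyl]prop‑2‑en‑1‑yl}‑4‑[(4‑methylphenylsulfonyloxy)methyl]pentan‑1‑ol
Conditions: 2‑methyl‑CBS‑oxazaborolidine (0.5 equiv) of the appropriate handedness, BH3·SMe2 (1.0 equiv), THF, −30 °C, slow addition of 20; MeOH
Reagents that add atoms: none
Why: Corey–Bakshi–Shibata reduction: with the aryl group as the large substituent the chosen catalyst enantiomer should deliver hydride to the face that gives the (R)‑carbinol at C2 (reagent control); low temperature and a limited amount of borane keep hydroboration of the styrene in check.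

Step 14
Reactants: 21 hydroxy tosylate from step 13
Product: 22 (2R,3S,5R)‑5‑{(R)‑(TBSO)[4‑(TIPSO)phenyl]methyl}‑2‑[4‑(TIPSO)phenyl]‑3‑{(E)‑3‑[4‑(TIPSO)phenyl]prop‑2‑en‑1‑yl}oxane
Conditions: NaH (1.5 equiv), THF, 0 °C → rt
Reagents that add atoms: none
Why: Intramolecular Williamson etherification, 6‑exo‑tet at the primary C6; the C2–O bond is not broken, so C2 keeps its configuration, and the irreversible closure locks the all‑cis ring with its axial aryl group.

Step 15
Reactants: 22 fully silylated oxane from step 14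
Product: 23 4‑[(2R,3S,5R)‑5‑[(R)‑hydroxy(4‑hydroxyphenyl)methyl]‑3‑[(E)‑3‑(4‑hydroxyphenyl)prop‑2‑en‑1‑yl]oxan‑2‑yl]phenol (CNP0182155.1)
Conditions: Bu4NF (6 equiv), AcOH (6 equiv), THF, 0 °C → rt
Reagents that add atoms: none
Why: Fluoride desilylation: the three aryl silyl ethers should cleave fast and the secondary alkyl silyl ether more slowly; the acetic acid buffer keeps the medium from becoming basic enough to open the p‑hydroxybenzylic C2–O1 or C7–O bonds through quinone methides.

**Compound list**

1 | methyl (E)‑3‑(4‑hydroxyphenyl)prop‑2‑enoate | COC(=O)/C=C/c1ccc(O)cc1 | starting material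
2 | methyl (E)‑3‑[4‑(triisopropylsilyloxy)phenyl]prop‑2‑enoate | COC(=O)/C=C/c1ccc(O[Si](C(C)C)(C(C)C)C(C)C)cc1 | intermediate
3 | (E)‑3‑[4‑(triisopropylsilyloxy)phenyl]prop‑2‑en‑1‑ol | OC/C=C/c1ccc(O[Si](C(C)C)(C(C)C)C(C)C)cc1 | intermediate
4 | (E)‑3‑[4‑(triisopropylsilyloxy)phenyl]prop‑2‑en‑1‑yl acetate | CC(=O)OC/C=C/c1ccc(O[Si](C(C)C)(C(C)C)C(C)C)cc1 | intermediate
5 | dimethyl malonate | COC(=O)CC(=O)OC | starting material
6 | dimethyl 2‑{(E)‑3‑[4‑(triisopropylsilyloxy)phenyl]prop‑2‑en‑1‑yl}propanedioate | COC(=O)C(C/C=C/c1ccc(O[Si](C(C)C)(C(C)C)C(C)C)cc1)C(=O)OC | intermediate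
7 | dimethyl 2,2‑bis{(E)‑3‑[4‑(triisopropylsilyloxy)phenyl]prop‑2‑en‑1‑yl}propanedioate | COC(=O)C(C/C=C/c1ccc(O[Si](C(C)C)(C(C)C)C(C)C)cc1)(C/C=C/c1ccc(O[Si](C(C)C)(C(C)C)C(C)C)cc1)C(=O)OC | intermediate
8 | formaldehyde (charged as paraformaldehyde) | C=O | starting material
9 | dimethyl 2‑{(E)‑3‑[4‑(triisopropylsilyloxy)phenyl]prop‑2‑en‑1‑yl}‑2‑{[(4R,5R)‑4‑[4‑(triisopropylsilyloxy)phenyl]‑1,3‑dioxan‑5‑yl]methyl}propanedioate | COC(=O)C(C/C=C/c1ccc(O[Si](C(C)C)(C(C)C)C(C)C)cc1)(C[C@H]1[C@@H](OCOC1)c1ccc(O[Si](C(C)C)(C(C)C)C(C)C)cc1)C(=O)OC | intermediate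
10 | ring‑opened acetal: C6 trimethylsilyl ether, C7 (2,2′‑bipyridin‑1‑ium‑1‑yl)methyl ether, triflate salt (drawn with silicon on the primary oxygen; the sense of opening does not affect the outcome) | COC(=O)C(C/C=C/c1ccc(O[Si](C(C)C)(C(C)C)C(C)C)cc1)(C[C@H](CO[Si](C)(C)C)[C@@H](OC[n+]1ccccc1-c1ccccn1)c1ccc(O[Si](C(C)C)(C(C)C)C(C)C)cc1)C(=O)OC.[O-]S(=O)(=O)C(F)(F)F | intermediate
11 | dimethyl 2‑{(2R,3R)‑3‑hydroxy‑2‑(hydroxymethyl)‑3‑[4‑(triisopropylsilyloxy)phenyl]propyl}‑2‑{(E)‑3‑[4‑(triisopropylsilyloxy)phenyl]prop‑2‑en‑1‑yl}propanedioate | COC(=O)C(C/C=C/c1ccc(O[Si](C(C)C)(C(C)C)C(C)C)cc1)(C[C@H](CO)[C@@H](O)c1ccc(O[Si](C(C)C)(C(C)C)C(C)C)cc1)C(=O)OC | intermediate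
12 | methyl (5R)‑5‑{(R)‑hydroxy[4‑(triisopropylsilyloxy)phenyl]methyl}‑2‑oxo‑3‑{(E)‑3‑[4‑(triisopropylsilyloxy)phenyl]prop‑2‑en‑1‑yl}oxane‑3‑carboxylate, both C3 epimers | COC(=O)C1(C/C=C/c2ccc(O[Si](C(C)C)(C(C)C)C(C)C)cc2)C[C@H](COC1=O)[C@@H](O)c1ccc(O[Si](C(C)C)(C(C)C)C(C)C)cc1 | intermediate
13 | methyl (5R)‑5‑{(R)‑(tert‑butyldimethylsilyloxy)[4‑(triisopropylsilyloxy)phenyl]methyl}‑2‑oxo‑3‑{(E)‑3‑[4‑(triisopropylsilyloxy)phenyl]prop‑2‑en‑1‑yl}oxane‑3‑carboxylate, both C3 epimers | COC(=O)C1(C/C=C/c2ccc(O[Si](C(C)C)(C(C)C)C(C)C)cc2)C[C@H](COC1=O)[C@@H](O[Si](C)(C)C(C)(C)C)c1ccc(O[Si](C(C)C)(C(C)C)C(C)C)cc1 | intermediate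
14 | (5R)‑5‑{(R)‑(tert‑butyldimethylsilyloxy)[4‑(triisopropylsilyloxy)phenyl]methyl}‑3‑{(E)‑3‑[4‑(triisopropylsilyloxy)phenyl]prop‑2‑en‑1‑yl}oxan‑2‑one, mixture of C3 epimers | O=C1OC[C@@H](CC1C/C=C/c1ccc(O[Si](C(C)C)(C(C)C)C(C)C)cc1)[C@@H](O[Si](C)(C)C(C)(C)C)c1ccc(O[Si](C(C)C)(C(C)C)C(C)C)cc1 | intermediate
15 | (3S,5R)‑5‑{(R)‑(tert‑butyldimethylsilyloxy)[4‑(triisopropylsilyloxy)phenyl]methyl}‑3‑{(E)‑3‑[4‑(triisopropylsilyloxy)phenyl]prop‑2‑en‑1‑yl}oxan‑2‑one (3,5‑cis) | O=C1OC[C@@H](C[C@@H]1C/C=C/c1ccc(O[Si](C(C)C)(C(C)C)C(C)C)cc1)[C@@H](O[Si](C)(C)C(C)(C)C)c1ccc(O[Si](C(C)C)(C(C)C)C(C)C)cc1 | intermediate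
16 | (2S,4R,5R)‑5‑(tert‑butyldimethylsilyloxy)‑4‑(hydroxymethyl)‑N‑methoxy‑N‑methyl‑5‑[4‑(triisopropylsilyloxy)phenyl]‑2‑{(E)‑3‑[4‑(triisopropylsilyloxy)phenyl]prop‑2‑en‑1‑yl}pentanamide | CON(C)C(=O)[C@@H](C/C=C/c1ccc(O[Si](C(C)C)(C(C)C)C(C)C)cc1)C[C@H](CO)[C@@H](O[Si](C)(C)C(C)(C)C)c1ccc(O[Si](C(C)C)(C(C)C)C(C)C)cc1 | intermediate
17 | (2S,4R,5R)‑5‑(tert‑butyldimethylsilyloxy)‑N‑methoxy‑N‑methyl‑4‑[(4‑methylphenylsulfonyloxy)methyl]‑5‑[4‑(triisopropylsilyloxy)phenyl]‑2‑{(E)‑3‑[4‑(triisopropylsilyloxy)phenyl]prop‑2‑en‑1‑yl}pentanamide | CON(C)C(=O)[C@@H](C/C=C/c1ccc(O[Si](C(C)C)(C(C)C)C(C)C)cc1)C[C@H](COS(=O)(=O)c1ccc(C)cc1)[C@@H](O[Si](C)(C)C(C)(C)C)c1ccc(O[Si](C(C)C)(C(C)C)C(C)C)cc1 | intermediate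
18 | (4‑bromophenoxy)triisopropylsilane | CC(C)[Si](Oc1ccc(Br)cc1)(C(C)C)C(C)C | starting material
19 | [4‑(triisopropylsilyloxy)phenyl]magnesium bromide | CC(C)[Si](Oc1ccc([Mg]Br)cc1)(C(C)C)C(C)C | intermediate
20 | (2S,4R,5R)‑5‑(tert‑butyldimethylsilyloxy)‑1,5‑bis[4‑(triisopropylsilyloxy)phenyl]‑2‑{(E)‑3‑[4‑(triisopropylsilyloxy)phenyl]prop‑2‑en‑1‑yl}‑4‑[(4‑methylphenylsulfonyloxy)methyl]pentan‑1‑one | O=C(c1ccc(O[Si](C(C)C)(C(C)C)C(C)C)cc1)[C@@H](C/C=C/c1ccc(O[Si](C(C)C)(C(C)C)C(C)C)cc1)C[C@H](COS(=O)(=O)c1ccc(C)cc1)[C@@H](O[Si](C)(C)C(C)(C)C)c1ccc(O[Si](C(C)C)(C(C)C)C(C)C)cc1 | intermediate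
21 | (1R,2S,4R,5R)‑5‑(tert‑butyldimethylsilyloxy)‑1,5‑bis[4‑(triisopropylsilyloxy)phenyl]‑2‑{(E)‑3‑[4‑(triisopropylsilyloxy)phenyl]prop‑2‑en‑1‑yl}‑4‑[(4‑methylphenylsulfonyloxy)methyl]pentan‑1‑ol | O[C@@H](c1ccc(O[Si](C(C)C)(C(C)C)C(C)C)cc1)[C@@H](C/C=C/c1ccc(O[Si](C(C)C)(C(C)C)C(C)C)cc1)C[C@H](COS(=O)(=O)c1ccc(C)cc1)[C@@H](O[Si](C)(C)C(C)(C)C)c1ccc(O[Si](C(C)C)(C(C)C)C(C)C)cc1 | intermediate
22 | (2R,3S,5R)‑5‑{(R)‑(tert‑butyldimethylsilyloxy)[4‑(triisopropylsilyloxy)phenyl]methyl}‑2‑[4‑(triisopropylsilyloxy)phenyl]‑3‑{(E)‑3‑[4‑(triisopropylsilyloxy)phenyl]prop‑2‑en‑1‑yl}oxane | CC(C)[Si](Oc1ccc(/C=C/C[C@H]2C[C@@H]([C@@H](O[Si](C)(C)C(C)(C)C)c3ccc(O[Si](C(C)C)(C(C)C)C(C)C)cc3)CO[C@H]2c2ccc(O[Si](C(C)C)(C(C)C)C(C)C)cc2)cc1)(C(C)C)C(C)C | intermediate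
23 | 4‑[(2R,3S,5R)‑5‑[(R)‑hydroxy(4‑hydroxyphenyl)methyl]‑3‑[(E)‑3‑(4‑hydroxyphenyl)prop‑2‑en‑1‑yl]oxan‑2‑yl]phenol | Oc1ccc(/C=C/C[C@H]2C[C@@H]([C@@H](O)c3ccc(O)cc3)CO[C@H]2c2ccc(O)cc2)cc1 | target

**Step count and risk**

Total: 15 steps. Longest linear sequence: 15 steps, from 1 to 23; 5, 8 and 18 enter as purchased materials.

Least certain steps:

*Step 5 (key step, proposed new method).* Three things may go wrong. Enantioface selection may be poor on an internal, strongly donor‑substituted styrene, because a long‑lived benzylic cation can escape the chiral ion pair. That cation may be captured by the second styrene arm in a six‑membered cation–alkene cyclisation instead of closing the dioxane. Conversion may also run on to the bis‑dioxane. The fallback uses known reactions only and gives up the Prins disconnection. It sets out from 6, made on purpose from 5 and one equivalent of 4 under the conditions of step 4 and isolated. Base‑catalysed conjugate addition of 6 to (R)‑3‑acryloyl‑4‑benzyl‑1,3‑oxazolidin‑2‑one (t‑BuOK cat., THF, 0 °C) would give the Michael adduct F1. A magnesium‑halide‑catalysed anti‑aldol reaction of F1 with 4‑(triisopropylsilyloxy)benzaldehyde (MgCl2, Et3N, Me3SiCl, ethyl acetate) would give the silylated aldol adduct F2; the chelated Z‑enolate is attacked on the face away from the benzyl group and the anti relationship is that of the trans‑dioxane. Et3N·3HF would remove the trimethylsilyl group to give the hydroxy imide F3, and LiBH4 (THF, one equivalent of MeOH, 0 °C) would cleave the auxiliary reductively while the hindered malonate esters are expected to survive. The route is rejoined at 11.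

*Step 6.* The benzylic C7–O bond may ionise under the silyl triflate, which would scramble C7 or lead to elimination, because the p‑silyloxy group stabilises that cation nearly as well as oxygen stabilises the oxocarbenium ion. The fallback replaces electrophile‑triggered ionisation by nucleophile‑assisted opening at low temperature. From 9, Me2BBr (CH2Cl2, −78 °C) delivers bromide to the acetal carbon within the boron complex and gives the bromomethyl ether borinate F4, which aqueous NaHCO3 hydrolyses; the route is rejoined at 11.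

*Step 7.* The free C7 hydroxyl may take part in acyl transfer (translactonisation onto C2, or a second lactone onto the remaining ester) if the base‑catalysed lactonisation is not stopped in time. The fallback protects first and lactonises second. From 11, selective silylation of the primary hydroxyl (Et3SiCl, imidazole, CH2Cl2, −40 °C) gives the mono‑triethylsilyl ether F5. Silylation of C7–OH (t‑BuMe2SiOTf, 2,6‑lutidine) gives the bis‑silyl ether F6. Buffered HF·pyridine (pyridine, THF, 0 °C) removes only the primary triethylsilyl group to give the hydroxy diester F7, which catalytic DBU closes; the route is rejoined at 13.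

*Step 9.* Two processes may fail: loss of silyl groups under hot iodide and carboxylate, and an unfavourable or slow cis/trans equilibration at C3. The fallback changes the way the ester is removed. From 13, Me3SnOH (1,2‑dichloroethane, 80 °C) hydrolyses the methyl ester to the lactone acid F8, which loses CO2 on heating in toluene (100 °C); the route is rejoined at 14 and the equilibration to 15 follows as before. If the equilibrium ratio is modest, the trans isomer is separated and resubjected.

*Step 13.* Facial selectivity may be poor because the ketone is flanked by an aryl group and an α‑branched chain of similar size, and the inherent bias of the C3 stereocentre may oppose the catalyst. The fallback makes C2 by aryl transfer instead of hydride transfer. From 17, i‑Bu2AlH (THF, −78 °C) gives the aldehyde F9. A catalytic enantioselective aryl transfer follows, with 4‑(triisopropylsilyloxy)phenylboronic acid, Et2Zn and a chiral amino alcohol ligand such as 3‑exo‑morpholinoisoborneol in the antipode that delivers the (1R) carbinol; there the catalyst only has to tell hydrogen from an alkyl chain. The route is rejoined at 21.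

**Further compounds**

F1 | step 5 | dimethyl 2‑{3‑[(R)‑4‑benzyl‑2‑oxo‑1,3‑oxazolidin‑3‑yl]‑3‑oxopropyl}‑2‑{(E)‑3‑[4‑(triisopropylsilyloxy)phenyl]prop‑2‑en‑1‑yl}propanedioate | COC(=O)C(C/C=C/c1ccc(O[Si](C(C)C)(C(C)C)C(C)C)cc1)(CCC(=O)N1[C@H](Cc2ccccc2)COC1=O)C(=O)OC
F2 | step 5 | anti‑aldol adduct of F1 as its trimethylsilyl ether | COC(=O)C(C/C=C/c1ccc(O[Si](C(C)C)(C(C)C)C(C)C)cc1)(C[C@@H]([C@@H](O[Si](C)(C)C)c1ccc(O[Si](C(C)C)(C(C)C)C(C)C)cc1)C(=O)N1[C@H](Cc2ccccc2)COC1=O)C(=O)OC
F3 | step 5 | free anti‑aldol adduct (hydroxy imide) | COC(=O)C(C/C=C/c1ccc(O[Si](C(C)C)(C(C)C)C(C)C)cc1)(C[C@@H]([C@@H](O)c1ccc(O[Si](C(C)C)(C(C)C)C(C)C)cc1)C(=O)N1[C@H](Cc2ccccc2)COC1=O)C(=O)OC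
F4 | step 6 | C7 bromomethyl ether, C6 dimethylborinate of diol 11 (drawn as one regioisomer of opening) | COC(=O)C(C/C=C/c1ccc(O[Si](C(C)C)(C(C)C)C(C)C)cc1)(C[C@H](COB(C)C)[C@@H](OCBr)c1ccc(O[Si](C(C)C)(C(C)C)C(C)C)cc1)C(=O)OC
F5 | step 7 | diol 11 with the primary hydroxyl as its triethylsilyl ether | COC(=O)C(C/C=C/c1ccc(O[Si](C(C)C)(C(C)C)C(C)C)cc1)(C[C@H](CO[Si](CC)(CC)CC)[C@@H](O)c1ccc(O[Si](C(C)C)(C(C)C)C(C)C)cc1)C(=O)OC
F6 | step 7 | F5 with the C7 hydroxyl as its tert‑butyldimethylsilyl ether | COC(=O)C(C/C=C/c1ccc(O[Si](C(C)C)(C(C)C)C(C)C)cc1)(C[C@H](CO[Si](CC)(CC)CC)[C@@H](O[Si](C)(C)C(C)(C)C)c1ccc(O[Si](C(C)C)(C(C)C)C(C)C)cc1)C(=O)OC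
F7 | step 7 | primary alcohol diester with C7 tert‑butyldimethylsilyl ether | COC(=O)C(C/C=C/c1ccc(O[Si](C(C)C)(C(C)C)C(C)C)cc1)(C[C@H](CO)[C@@H](O[Si](C)(C)C(C)(C)C)c1ccc(O[Si](C(C)C)(C(C)C)C(C)C)cc1)C(=O)OC
F8 | step 9 | (5R)‑5‑{(R)‑(tert‑butyldimethylsilyloxy)[4‑(triisopropylsilyloxy)phenyl]methyl}‑2‑oxo‑3‑{(E)‑3‑[4‑(triisopropylsilyloxy)phenyl]prop‑2‑en‑1‑yl}oxane‑3‑carboxylic acid, both C3 epimers | OC(=O)C1(C/C=C/c2ccc(O[Si](C(C)C)(C(C)C)C(C)C)cc2)C[C@H](COC1=O)[C@@H](O[Si](C)(C)C(C)(C)C)c1ccc(O[Si](C(C)C)(C(C)C)C(C)C)cc1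
F9 | step 13 | (2S,4R,5R)‑5‑(tert‑butyldimethylsilyloxy)‑4‑[(4‑methylphenylsulfonyloxy)methyl]‑5‑[4‑(triisopropylsilyloxy)phenyl]‑2‑{(E)‑3‑[4‑(triisopropylsilyloxy)phenyl]prop‑2‑en‑1‑yl}pentanal | O=C[C@@H](C/C=C/c1ccc(O[Si](C(C)C)(C(C)C)C(C)C)cc1)C[C@H](COS(=O)(=O)c1ccc(C)cc1)[C@@H](O[Si](C)(C)C(C)(C)C)c1ccc(O[Si](C(C)C)(C(C)C)C(C)C)cc1
A1 | alternative 1 | 1,5‑bis[(R)‑4‑benzyl‑2‑oxo‑1,3‑oxazolidin‑3‑yl]pentane‑1,5‑dione | O=C(CCCC(=O)N1[C@H](Cc2ccccc2)COC1=O)N1[C@H](Cc2ccccc2)COC1=O
A2 | alternative 1 | 4‑(tert‑butyldimethylsilyloxy)benzaldehyde | O=Cc1ccc(O[Si](C)(C)C(C)(C)C)cc1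
A3 | alternative 1 | twofold‑symmetric anti,anti bis‑aldol adduct | O=C(N1[C@H](Cc2ccccc2)COC1=O)[C@H]([C@@H](O)c1ccc(O[Si](C)(C)C(C)(C)C)cc1)C[C@@H]([C@@H](O)c1ccc(O[Si](C)(C)C(C)(C)C)cc1)C(=O)N1[C@H](Cc2ccccc2)COC1=O
A4 | alternative 2 | (R)‑[4‑(tert‑butyldimethylsilyloxy)phenyl][(S)‑cyclohex‑3‑en‑1‑yl]methanol | O[C@@H](c1ccc(O[Si](C)(C)C(C)(C)C)cc1)[C@@H]1CC=CCC1
A5 | alternative 2 | 2‑aryl‑3‑oxabicyclo[3.3.1]non‑6‑ene with equatorial aryl group | C1[C@H]2C[C@@H](C=C1)CO[C@H]2c1ccc(O[Si](C)(C)C(C)(C)C)cc1
A6 | alternative 3 | cis‑2‑aryl‑3‑alkyl cyclopropane‑1,1‑diester with free C6 hydroxyl | COC(=O)C1(C(=O)OC)[C@H](c2ccc(OS(C)(=O)=O)cc2)[C@@H]1C[C@H](CO)[C@@H](O[Si](C)(C)C(C)(C)C)c1ccc(O[Si](C)(C)C(C)(C)C)cc1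
A7 | alternative 3 | all‑cis 2‑aryl‑3‑(malonyl)‑5‑[aryl(silyloxy)methyl]oxane | COC(=O)C(C(=O)OC)[C@H]2C[C@@H]([C@@H](O[Si](C)(C)C(C)(C)C)c3ccc(O[Si](C)(C)C(C)(C)C)cc3)CO[C@H]2c2ccc(OS(C)(=O)=O)cc2
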